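**Retrosynthetic overview**

1. Ring A = enolised acyl triketone, ring B = spiro cyclohexane, ring C = cyclopentane (primed locants follow the spiro[cyclohexene-1,5'-indene] names). Target 15 ⇐ ring-B ketone 14 by methyl addition at C-7', so the last tertiary alcohol comes from a carbonyl and the prenyl alkenes are never exposed to alkene chemistry.
2. 14 ⇐ enol ether 13 ⇐ dienone 12: rings B and C and the spiro carbon C-1 close together in one intramolecular Diels–Alder reaction (bonds C-1–C-4' and C-3a'–C-7a').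
3. 12 ⇐ Knoevenagel union of triketone 4 (ring A, from acylphloroglucinol 1 by geminal diprenylation) with 2-methoxy enal 11.
4. 11 ⇐ (S)-linalool 5: ozonolysis to lactol 7, then two-carbon extension by Horner–Wadsworth–Emmons olefination. The linalool carbinol becomes C-3' and steers C-1, C-3a', C-7a' and C-7'.
5. Ring order: A (bought aromatic, dearomatised) → B and C together → C-7' carbinol.

Assumption: compounds 1, 2, 5 and 8 are catalogue chemicals, 5 being the (S)-(+)-enantiomer of linalool (coriander oil).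

**Step 1**
Reactants: 1 2-methyl-1-(2,4,6-trihydroxyphenyl)propan-1-one (isobutyrylphloroglucinol); 2 1-bromo-3-methylbut-2-ene (prenyl bromide, 2.1 equiv)
Product: 4 3-hydroxy-2-(2-methylpropanoyl)-4,4-bis(3-methylbut-2-en-1-yl)cyclohex-2-ene-1,5-dione (achiral geminal diprenyl triketone), via monoprenyl phenol 3 (not isolated)
Conditions: NaOMe, MeOH, 0 °C to 23 °C; chromatography
Reagents that add atoms: none
Why: Double C-alkylation of the phenoxide (alkylative dearomatisation) in which, after the first prenylation to 3, part of the second prenyl group enters at the same, most electron-rich carbon and gives the non-aromatic geminal triketone 4, separable from the 3,5-diprenyl isomer, with no stereocentre formed.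

**Step 2**
Reactants: 5 (3S)-3,7-dimethylocta-1,6-dien-3-ol, (S)-(+)-linalool
Product: 7 (5S)-5-ethenyl-5-methyloxolan-2-ol (both anomers; lactol of (4S)-4-hydroxy-4-methylhex-5-enal), via secondary ozonide 6 (not isolated)
Conditions: O3 (1 equiv), CH2Cl2, −78 °C; then Me2S, −78 °C to 23 °C
Reagents that add atoms: ozone, O=[O+][O-]
Why: Ozonolysis with reductive work-up cleaves the electron-rich trisubstituted alkene much faster than the vinyl group, the freed aldehyde is trapped as a lactol by the tertiary hydroxyl, and the carbinol stereocentre is untouched.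

**Step 3**
Reactants: 7 (5S)-5-ethenyl-5-methyloxolan-2-ol; 8 methyl 2-(dimethoxyphosphoryl)-2-methoxyacetate
Product: 9 methyl (2Z,6S)-6-hydroxy-2-methoxy-6-methylocta-2,7-dienoate
Conditions: NaH, THF, 0 °C to 23 °C
Reagents that add atoms: none
Why: Horner–Wadsworth–Emmons olefination of the open hydroxy-aldehyde form of the lactol, in which the stabilised phosphonate places the chain trans to the ester (Z by sequence rule) and no stereocentre is made or touched.

**Step 4**
Reactants: 9 methyl (2Z,6S)-6-hydroxy-2-methoxy-6-methylocta-2,7-dienoate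
Product: 10 (2Z,6S)-2-methoxy-6-methylocta-2,7-diene-1,6-diol
Conditions: i-Bu2AlH, CH2Cl2, −78 °C to 0 °C
Reagents that add atoms: none
Why: Hydride reduction of the conjugated ester to the allylic alcohol leaves the enol ether, the vinyl group and the tertiary carbinol unchanged.

**Step 5**
Reactants: 10 (2Z,6S)-2-methoxy-6-methylocta-2,7-diene-1,6-diol
Product: 11 (2Z,6S)-6-hydroxy-2-methoxy-6-methylocta-2,7-dienal
Conditions: MnO2, CH2Cl2, 23 °C
Reagents that add atoms: none
Why: Allylic oxidation with MnO2 acts only on the primary allylic alcohol (the tertiary alcohol cannot be oxidised) and keeps the double-bond geometry.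

**Step 6**
Reactants: 4 3-hydroxy-2-(2-methylpropanoyl)-4,4-bis(3-methylbut-2-en-1-yl)cyclohex-2-ene-1,5-dione; 11 (2Z,6S)-6-hydroxy-2-methoxy-6-methylocta-2,7-dienal
Product: 14 (1S,3'S,3a'R,7a'S)-3',4-dihydroxy-3'-methyl-3-(2-methylpropanoyl)-5,5-bis(3-methylbut-2-en-1-yl)octahydrospiro[cyclohex-3-ene-1,5'-indene]-2,6,7'-trione (trans-fused ring-B ketone), via Knoevenagel dienone 12 (not isolated), via enol-ether cycloadduct 13 (not isolated)
Conditions: ethylenediammonium diacetate (20 mol%), 4 Å molecular sieves, PhMe, 23 °C then 110 °C (sealed tube); then HCl (1 M aq), THF, 23 °C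
Reagents that add atoms: water, O
Why: Knoevenagel condensation at the only CH-acidic ring carbon of 4 gives the 1,1-diacyl diene 12, whose thermal intramolecular Diels–Alder reaction with the tethered vinyl group (three-atom tether) closes rings B and C and the spiro carbon in one event — the (S)-carbinol of the tether holds its hydroxyl toward the incoming triketone and its methyl away so the vinyl group adds to one face only, the tether-anti transition state gives the trans ring fusion, and the carbonyl flanked by the two prenyl groups takes the uncrowded outside position of the diene terminus, which sets C-1 as S — after which aqueous acid hydrolyses the enol ether to the ketone and lets C-7a', now alpha to it, settle in the trans-fused form.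

**Step 7**
Reactants: 14 (1S,3'S,3a'R,7a'S)-ring-B ketone
Product: 15 (1S,3'S,3a'R,7'R,7a'S)-3',4,7'-trihydroxy-3',7'-dimethyl-3-(2-methylpropanoyl)-5,5-bis(3-methylbut-2-en-1-yl)octahydrospiro[cyclohex-3-ene-1,5'-indene]-2,6-dione (CNP0273836.6)
Conditions: CeCl3, MeLi (excess), THF, −78 °C; then NH4Cl (aq)
Reagents that add atoms: methyllithium, [Li]C
Why: Organocerium 1,2-addition (Imamoto conditions) reaches only the C-7' ketone, because the ring-A ketone lies between two quaternary carbons and the acyl-enol unit is masked as its salt, and the methyl group enters equatorially because the axial face of C-7' is blocked by the syn-axial ring-A carbonyl carbon and H-3a', which gives the axial 7'R alcohol.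

**Compound list**

1 | 2-methyl-1-(2,4,6-trihydroxyphenyl)propan-1-one (isobutyrylphloroglucinol) | CC(C)C(=O)c1c(O)cc(O)cc1O | starting material
2 | 1-bromo-3-methylbut-2-ene (prenyl bromide) | CC(C)=CCBr | starting material
3 | 2-methyl-1-[2,4,6-trihydroxy-3-(3-methylbut-2-en-1-yl)phenyl]propan-1-one | CC(C)C(=O)c1c(O)cc(O)c(CC=C(C)C)c1O | intermediate
4 | 3-hydroxy-2-(2-methylpropanoyl)-4,4-bis(3-methylbut-2-en-1-yl)cyclohex-2-ene-1,5-dione (enol form of the 4,4-diprenyl triketone, achiral) | CC(C)=CCC1(CC=C(C)C)C(=O)CC(=O)C(C(=O)C(C)C)=C1O | intermediate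
5 | (3S)-3,7-dimethylocta-1,6-dien-3-ol, (S)-(+)-linalool | C=C[C@@](C)(O)CCC=C(C)C | starting material
6 | 5-[(3S)-3-hydroxy-3-methylpent-4-en-1-yl]-3,3-dimethyl-1,2,4-trioxolane (secondary ozonide) | C=C[C@@](C)(O)CCC1OOC(C)(C)O1 | intermediate
7 | (5S)-5-ethenyl-5-methyloxolan-2-ol (both anomers; lactol of (4S)-4-hydroxy-4-methylhex-5-enal) | C=C[C@]1(C)CCC(O)O1 | intermediate
8 | methyl 2-(dimethoxyphosphoryl)-2-methoxyacetate | COC(=O)C(OC)P(=O)(OC)OC | starting material
9 | methyl (2Z,6S)-6-hydroxy-2-methoxy-6-methylocta-2,7-dienoate | C=C[C@@](C)(O)CC/C=C(\OC)C(=O)OC | intermediate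
10 | (2Z,6S)-2-methoxy-6-methylocta-2,7-diene-1,6-diol | C=C[C@@](C)(O)CC/C=C(\OC)CO | intermediate
11 | (2Z,6S)-6-hydroxy-2-methoxy-6-methylocta-2,7-dienal | C=C[C@@](C)(O)CC/C=C(\OC)C=O | intermediate
12 | 3-hydroxy-6-[(2Z,6S)-6-hydroxy-2-methoxy-6-methylocta-2,7-dien-1-ylidene]-2-(2-methylpropanoyl)-4,4-bis(3-methylbut-2-en-1-yl)cyclohex-2-ene-1,5-dione (ring–chain double bond geometry not fixed) | CC(C)=CCC1(CC=C(C)C)C(=O)C(=CC(/OC)=C/CC[C@](C)(O)C=C)C(=O)C(C(=O)C(C)C)=C1O | intermediate
13 | (1S,3'S,3a'R,7a'S)-3',4-dihydroxy-7'-methoxy-3'-methyl-3-(2-methylpropanoyl)-5,5-bis(3-methylbut-2-en-1-yl)-1',2',3',3a',4',7a'-hexahydrospiro[cyclohex-3-ene-1,5'-indene]-2,6-dione (trans ring fusion) | CC(C)=CCC1(CC=C(C)C)C(=O)[C@@]2(C[C@@H]3[C@H](CC[C@]3(C)O)C(OC)=C2)C(=O)C(C(=O)C(C)C)=C1O | intermediate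
14 | (1S,3'S,3a'R,7a'S)-3',4-dihydroxy-3'-methyl-3-(2-methylpropanoyl)-5,5-bis(3-methylbut-2-en-1-yl)octahydrospiro[cyclohex-3-ene-1,5'-indene]-2,6,7'-trione (trans ring fusion) | CC(C)=CCC1(CC=C(C)C)C(=O)[C@@]2(C[C@@H]3[C@H](CC[C@]3(C)O)C(=O)C2)C(=O)C(C(=O)C(C)C)=C1O | intermediate
15 | (1S,3'S,3a'R,7'R,7a'S)-3',4,7'-trihydroxy-3',7'-dimethyl-3-(2-methylpropanoyl)-5,5-bis(3-methylbut-2-en-1-yl)octahydrospiro[cyclohex-3-ene-1,5'-indene]-2,6-dione, CNP0273836.6 | CC(C)=CCC1(CC=C(C)C)C(=O)[C@@]2(C[C@@H]3[C@H](CC[C@]3(C)O)[C@](C)(O)C2)C(=O)C(C(=O)C(C)C)=C1O | target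

**Step count and risks**

Total step count: 7. Longest linear sequence: 6 steps (5 → 7 → 9 → 10 → 11 → 14 → 15).

The three steps most likely to fail:

Step 6 (condensation and cycloaddition). Dienone 12 can close reversibly through a carbonyl oxygen or add its own tertiary hydroxyl, and its donor-substituted diene is poorly matched to the unactivated vinyl group. The control of C-1, of the face of attack and of the trans ring fusion rests on conformational arguments only. The fallback sets out from lactol 7 (with triketone 4 as before) and comes back to the route at ketone 14. Wittig reaction of 7 with (triphenylphosphoranylidene)acetaldehyde (PhMe, 80 °C) gives (2E,6S)-6-hydroxy-6-methylocta-2,7-dienal F3. Condensation with 4 under the same catalyst gives the donor-free, uniformly electron-poor dienone 3-hydroxy-6-[(2E,6S)-6-hydroxy-6-methylocta-2,7-dien-1-ylidene]-2-(2-methylpropanoyl)-4,4-bis(3-methylbut-2-en-1-yl)cyclohex-2-ene-1,5-dione F4, which has no acid-labile enol ether and cyclises on heating to the ring-B alkene (1S,3'S,3a'R,7a'R)-3',4-dihydroxy-3'-methyl-3-(2-methylpropanoyl)-5,5-bis(3-methylbut-2-en-1-yl)-1',2',3',3a',4',7a'-hexahydrospiro[cyclohex-3-ene-1,5'-indene]-2,6-dione F5. A Wacker-type oxidation (PdCl2, CuCl, O2, DMF–H2O) then places the carbonyl on C-7', the alkene carbon remote from the quaternary spiro centre, and leaves the trisubstituted prenyl alkenes alone, giving 14.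

Step 1 (geminal diprenylation). The second prenyl group may prefer the free ring carbon and give mainly the 3,5-diprenyl isomer. The fallback sets out from 1 and comes back at 4. Monobromination (N-bromosuccinimide, MeCN, 0 °C) gives 1-(3-bromo-2,4,6-trihydroxyphenyl)-2-methylpropan-1-one F1, which has only one ring CH left. The same NaOMe/prenyl bromide treatment can then place both prenyl groups only on that carbon, giving 6-bromo-3-hydroxy-2-(2-methylpropanoyl)-4,4-bis(3-methylbut-2-en-1-yl)cyclohex-2-ene-1,5-dione F2. Zn in AcOH removes the blocking bromine from the 2-bromo-1,3-dione and gives 4.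

Step 7 (methyl addition). The reagent may enolise the C-7' ketone, touch the ring-A ketone, or add from the wrong face. The fallback sets out from 14 and comes back at 15. Wittig methylenation (Ph3P=CH2, excess, THF) gives (1S,3'S,3a'R,7a'S)-3',4-dihydroxy-3'-methyl-7'-methylidene-3-(2-methylpropanoyl)-5,5-bis(3-methylbut-2-en-1-yl)octahydrospiro[cyclohex-3-ene-1,5'-indene]-2,6-dione F6. Oxymercuration–demercuration (Hg(OAc)2, THF–H2O; then NaBH4, NaOH) hydrates the 1,1-disubstituted alkene in the Markovnikov sense far faster than the two trisubstituted prenyl alkenes. Oxygen enters axially, assisted by the syn-axial ring-A carbonyl, to give the same 7'R alcohol 15.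

**Further compounds**

F1 | step 1 | 1-(3-bromo-2,4,6-trihydroxyphenyl)-2-methylpropan-1-one | CC(C)C(=O)c1c(O)cc(O)c(Br)c1O
F2 | step 1 | 6-bromo-3-hydroxy-2-(2-methylpropanoyl)-4,4-bis(3-methylbut-2-en-1-yl)cyclohex-2-ene-1,5-dione | CC(C)=CCC1(CC=C(C)C)C(=O)C(Br)C(=O)C(C(=O)C(C)C)=C1O
F3 | step 6 | (2E,6S)-6-hydroxy-6-methylocta-2,7-dienal | C=C[C@@](C)(O)CC/C=C/C=O
F4 | step 6 | 3-hydroxy-6-[(2E,6S)-6-hydroxy-6-methylocta-2,7-dien-1-ylidene]-2-(2-methylpropanoyl)-4,4-bis(3-methylbut-2-en-1-yl)cyclohex-2-ene-1,5-dione | CC(C)=CCC1(CC=C(C)C)C(=O)C(=C/C=C/CC[C@](C)(O)C=C)C(=O)C(C(=O)C(C)C)=C1O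
F5 | step 6 | (1S,3'S,3a'R,7a'R)-3',4-dihydroxy-3'-methyl-3-(2-methylpropanoyl)-5,5-bis(3-methylbut-2-en-1-yl)-1',2',3',3a',4',7a'-hexahydrospiro[cyclohex-3-ene-1,5'-indene]-2,6-dione | CC(C)=CCC1(CC=C(C)C)C(=O)[C@@]2(C[C@@H]3[C@H](CC[C@]3(C)O)C=C2)C(=O)C(C(=O)C(C)C)=C1O
F6 | step 7 | (1S,3'S,3a'R,7a'S)-3',4-dihydroxy-3'-methyl-7'-methylidene-3-(2-methylpropanoyl)-5,5-bis(3-methylbut-2-en-1-yl)octahydrospiro[cyclohex-3-ene-1,5'-indene]-2,6-dione | CC(C)=CCC1(CC=C(C)C)C(=O)[C@@]2(C[C@@H]3[C@H](CC[C@]3(C)O)C(=C)C2)C(=O)C(C(=O)C(C)C)=C1O
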